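## The problem

Target **16**, 2-heptyl-4-[(2-hydroxy-4-methoxy-6-pentylbenzoyl)oxy]-6-methoxybenzoic acid, is a depside: two benzene rings joined only by an aryl ester, C1 of ring A to C7(=O) to O4 of ring B. No ring has to be built, and there is no stereocentre or stereogenic double bond, so stereocontrol plays no part. The difficulties are crowding, regiochemistry and telling the oxygen functions apart. The acyl carbon C7 sits on C1 of ring A between the C2 hydroxyl and the C6 pentyl chain, so esterification by attack on an activated di-ortho-substituted benzoic acid is slow. The carboxyl of ring B is flanked in the same way by heptyl and methoxy. Ring A needs a free hydroxyl at C2 but a methyl ether at C4, and ring B needs a methyl ether at C6 beside a free acid. The aryl ester is the fragile group: hydroxide, alkoxides and amines cleave it, a phenoxide on ring A can expel the ring B phenoxide, and ether-cleaving Lewis acids would also remove the methyl ethers ortho to the carbonyl groups. The ring B acid therefore cannot be unmasked by saponification. A short convergent route is possible because C7 is a single carbon between an aryl carbon and a phenolic oxygen, so it can be supplied as carbon monoxide between an aryl iodide (C1 of ring A) and a phenol (O4 of ring B).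

## Retrosynthesis

**16 from 15.** The last bond cut is the O–C(CH3)3 bond of a tert-butyl ester on the ring B carboxyl. A methyl or ethyl ester would need hydroxide, which the C7 ester does not survive. A benzyl ester would fall together with the ring A benzyl ethers and leave a free acid during the methylation. The tert-butyl ester leaves by alkyl–oxygen fission in acid, which never touches an acyl carbon. The forward step must cleave it without alkylating the electron-rich rings.

**15 from 14, and 14 from 13.** Next the C4 O–CH3 bond of ring A is cut, then both O–benzyl bonds. Carrying ring A as a symmetric dibenzyl ether means its iodination has only one possible outcome next to the pentyl chain. An unsymmetrical benzyl/methyl ether would offer two different sites. In diphenol **14** the C2 hydroxyl is hydrogen-bonded to the C7 carbonyl, so the C4 hydroxyl is the more acidic and more exposed one. The forward steps are a clean hydrogenolysis and a chemoselective mono-methylation without strong base.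

**13 from 4, 11 and 12 (key disconnection).** Both bonds to C7 are cut at once: C1 of ring A to C7, and C7 to O4 of ring B. This leaves aryl iodide **4**, carbon monoxide **12** and phenol **11**. The neighbouring cut (only the C7–O4 bond) leads back to a di-ortho-substituted benzoic acid that must be made and then activated. The carbonylative cut replaces that acid by an acylpalladium formed in place. The precursors are two monocyclic arenes of similar size, so the route is convergent. The forward reaction must insert CO before any direct C–O coupling and must tolerate the crowding around the C–I bond.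

**4 from 3, and 3 from 1 and 2.** The C–I bond and the two O–benzyl bonds are cut, leading to olivetol **1** and two equivalents of benzyl bromide **2**. Ring A is thus bought with its pentyl chain and both oxygens in place. In **3** the two carbons next to the pentyl chain are equivalent, each ortho to one benzyloxy group and para to the other. Iodination must occur there and not between the two oxygens, and must stop after one iodine.

**11 from 9 (through 10), 9 from 8, and 8 from 5 and 6 (through 7).** The C4–O bond of ring B is cut back to a C–H bond. In ester **9**, C4 is the only ring carbon without an ortho substituent, so a sterically governed C–H borylation to boronate **10** and oxidation places the hydroxyl there. No electrophilic substitution would do this, since the methoxy group directs to C3 and C5. The tert-butyl ester is then cut to acid **8**, and the benzylic C–C bond of the heptyl chain is cut to 2-methoxy-6-methylbenzoic acid **5** and 1-iodohexane **6**, joined through dianion **7**. Each precursor is a simple commercial arene or alkyl halide.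

## Roads not taken

**Alternative 1: biomimetic aldol closure of ring A on the preformed ester.** The cut is the C1–C6 bond of ring A. The precursor is the linear triketo ester **A1** (tert-butyl 2-heptyl-6-methoxy-4-[(3,5,7-trioxododecanoyl)oxy]benzoate). Under a mild amine base its chain C2 methylene would add to the chain C7 ketone, and dehydration with enolisation would give **A2**, which is the same compound as **14**.
- Merits: the pentyl chain, both hydroxyls and the acyl carbon are in place by construction. There is no aromatic substitution regiochemistry, no protecting group on ring A and no metal. It joins the chosen endgame one step later, saving the hydrogenolysis.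
- Weak points: **A1** is an active aryl ester carrying three enolisable ketones. Lactonisation through the C5 enol oxygen, or Claisen closure of C6 onto C1, would both expel the ring B phenoxide and destroy the ester. The aldol mode must beat two closures that have a good leaving group. Making **A1** also means attaching a polyketo acid equivalent to phenol **11**, which costs several steps of sensitive polycarbonyl chemistry.
- Comparison: the chosen plan spends one more step after the key step, but it buys ring A instead of building it and forms the ester by a reaction with no competing closure.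

**Alternative 2: inverse-demand Diels–Alder of a pyrone.** The cuts are the C3–C4 and C5–C6 bonds of ring A. Pyrone ester **A3** (4-[(benzyloxy)carbonyl]-3-heptyl-5-methoxyphenyl 4-(benzyloxy)-2-oxo-6-pentyl-2H-pyran-5-carboxylate) would react with ketene acetal **A4** (1,1-dimethoxyethene). Decarboxylative opening of the bridged adduct and elimination of one methoxy group would give **A5** (benzyl 4-{[2-(benzyloxy)-4-methoxy-6-pentylbenzoyl]oxy}-2-heptyl-6-methoxybenzoate).
- Merits: the C4 methyl ether arrives already distinguished from the C2 oxygen, and one hydrogenolysis of **A5** removes the benzyl ether and benzyl ester together. The endgame is one step against three in the chosen plan, with no selective methylation. This is a real advantage.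
- Weak points: the 4-alkoxy group raises the LUMO of **A3**, and the new bond to the acetal CH2 must form at the pentyl-bearing pyrone C6. The reaction would need heat, under which **A4** oligomerises. **A3** must itself be made by acylating the ring B phenol with a crowded pyrone carboxylic acid, so the hindered esterification is moved, not avoided, and the pyrone acid needs its own multistep synthesis.
- Comparison: the chosen plan has a longer endgame, but every step before it is short and ring A comes from a commercial resorcinol.

**Alternative 3: Diels–Alder of an aryl ynoate with a dioxygenated silyl ketene acetal diene.** The cuts are the C1–C2 and C5–C6 bonds of ring A. Ynoate **A6** (tert-butyl 2-heptyl-6-methoxy-4-(oct-2-ynoyloxy)benzoate) would react with diene **A7** (1,3-dimethoxy-1-(trimethylsilyloxy)buta-1,3-diene). Desilylation and elimination of one methoxy group would give **A8**, which is the same compound as **15**.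
- Merits: **A6** is one unhindered acylation from phenol **11**, the regiochemistry is fixed by the polarity of both partners, and the product is the penultimate compound with the hydroxyl and methyl ether already in the right places. On paper this is the shortest route, about six steps against nine, with no ring A protecting groups and no selective methylation.
- Weak points: a 3-alkyl ynoate is a sluggish dienophile, and **A7** does not survive the prolonged heating such dienophiles need. The nucleophilic terminus of **A7** can also attack the aryl ester carbonyl and release the ring B phenoxide.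
- Comparison: this road is shorter. The chosen plan accepts three more steps in exchange for a key step whose elementary steps are all well established and whose partners are stable.

Key step: step 6

Remark on the chemistry: the target has no stereocentre and no stereogenic double bond, so all SMILES strings below are complete without stereodescriptors.

## Route

Step 1
Reactants: 1 olivetol (5-pentylbenzene-1,3-diol); 2 benzyl bromide (2.2 equiv in all)
Product: 3 1,3-bis(benzyloxy)-5-pentylbenzene
Conditions: BnBr (2.2 equiv), K2CO3 (3 equiv), DMF, 60 °C
Reagents that add atoms: benzyl bromide (the second equivalent of 2, which supplies the second benzyl group), BrCc1ccccc1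
Why: Double Williamson ether synthesis; both phenoxides of the symmetric resorcinol are O-alkylated, each by one molecule of the reactive benzylic bromide, in a polar aprotic solvent, and nothing else in 1 reacts.

Step 2
Reactants: 3 1,3-bis(benzyloxy)-5-pentylbenzene
Product: 4 1,5-bis(benzyloxy)-2-iodo-3-pentylbenzene
Conditions: NIS (1.05 equiv), MeCN, 0 °C to rt, dark
Reagents that add atoms: N-iodosuccinimide, O=C1CCC(=O)N1I
Why: Electrophilic aromatic iodination; the two equivalent carbons next to the pentyl chain (ortho to one benzyloxy, para to the other) are attacked in preference to the carbon between the two benzyloxy groups, as is usual for halogenation of 5-alkylresorcinol diethers, and one equivalent of NIS at low temperature limits di-iodination.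

Step 3
Reactants: 5 2-methoxy-6-methylbenzoic acid; 6 1-iodohexane
Product: 8 2-heptyl-6-methoxybenzoic acid, via dilithiated 2-methoxy-6-methylbenzoic acid 7 (not isolated)
Conditions: LiN(iPr)2 (2.2 equiv), THF, −78 to 0 °C; then 6, −78 °C to rt; aq. HCl
Reagents that add atoms: lithium diisopropylamide, [Li+].CC(C)[N-]C(C)C (lithium in intermediate 7 only)
Why: Lateral lithiation of an ortho-toluic acid; the carboxylate forms first and stabilises the benzylic lithium of dianion 7, whose carbon terminus is the more nucleophilic site and is alkylated by the primary iodide in an SN2 reaction, and acid work-up returns the carboxylic acid.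

Step 4
Reactants: 8 2-heptyl-6-methoxybenzoic acid
Product: 9 tert-butyl 2-heptyl-6-methoxybenzoate
Conditions: Cl3CC(=NH)OtBu (2 equiv), BF3·OEt2 (cat.), CH2Cl2–cyclohexane, rt
Reagents that add atoms: tert-butyl 2,2,2-trichloroacetimidate, CC(C)(C)OC(=N)C(Cl)(Cl)Cl
Why: Esterification with a trichloroacetimidate; the protonated imidate releases a tert-butyl cation that is captured by the carboxylate oxygen, so the crowded carbonyl carbon is never attacked and the two ortho substituents do not slow the reaction.

Step 5
Reactants: 9 tert-butyl 2-heptyl-6-methoxybenzoate
Product: 11 tert-butyl 2-heptyl-4-hydroxy-6-methoxybenzoate, via the C4 pinacol boronate 10 (not isolated)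
Conditions: HBpin (2 equiv), [Ir(OMe)(cod)]2 (1.5 mol %), 4,4′-di-tert-butyl-2,2′-bipyridine (3 mol %), THF, 80 °C; evaporate; then Oxone (2KHSO5·KHSO4·K2SO4), acetone–H2O, rt
Reagents that add atoms: pinacolborane, [H]B1OC(C)(C)C(C)(C)O1 (boron in intermediate 10 only); potassium peroxymonosulfate (the active salt of Oxone), [K+].[O-]S(=O)(=O)OO
Why: Iridium-catalysed aromatic C–H borylation is sterically governed; in the 1,2,3-trisubstituted ring of 9 only C4 has no ortho substituent (C3 is next to heptyl, C5 next to methoxy), so boron enters para to the ester, and Oxone then converts the C–B bond into C–OH at the same carbon by 1,2-aryl shift from boron to oxygen in the same flask.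

Step 6
Reactants: 4 1,5-bis(benzyloxy)-2-iodo-3-pentylbenzene; 11 tert-butyl 2-heptyl-4-hydroxy-6-methoxybenzoate; 12 carbon monoxide
Product: 13 tert-butyl 4-{[2,4-bis(benzyloxy)-6-pentylbenzoyl]oxy}-2-heptyl-6-methoxybenzoate
Conditions: Pd(OAc)2 (5 mol %), Xantphos (7.5 mol %), Et3N (3 equiv), CO (1 atm), dry toluene, 90 °C
Reagents that add atoms: none
Why: Pd(OAc)2 (divalent palladium) is reduced in the flask to zerovalent palladium bound by Xantphos, which inserts into the C–I bond of 4; CO then coordinates and migrates into the aryl–palladium bond, relieving the crowding between the metal and the two ortho substituents (benzyloxy and pentyl), to give an aroylpalladium iodide. The phenoxide of 11, formed with Et3N, replaces iodide on the metal and C–O reductive elimination (or direct attack of the phenoxide on the acyl carbon) releases ester 13 and zerovalent palladium, while Et3N takes up HI. The closest known reaction type is the palladium-catalysed aryloxycarbonylation of aryl iodides with CO and phenols under Pd(OAc)2 and a wide-bite-angle diphosphine at atmospheric pressure. Two bonds form, C1 of ring A to C7 and C7 to O4 of ring B; no ring closes and no stereocentre arises. The selectivity needed is chemoselectivity: carbonylative coupling must outrun direct C–O coupling to a diaryl ether and reduction of the iodide, and the hydroxyl of 11 must be the only nucleophile. The CO atmosphere and the fast insertion into a hindered aryl–palladium bond secure the first, and the absence of any other free hydroxyl, amine or water secures the second. The hydroxyl of 11 is flanked by two hydrogens, so crowding lies only on the acyl side, where an acylpalladium is far more reactive than any derivative of the di-ortho-substituted acid; the benzyl ethers, the methyl ether and the tert-butyl ester are inert to these conditions.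

Step 7
Reactants: 13 tert-butyl 4-{[2,4-bis(benzyloxy)-6-pentylbenzoyl]oxy}-2-heptyl-6-methoxybenzoate
Product: 14 tert-butyl 4-[(2,4-dihydroxy-6-pentylbenzoyl)oxy]-2-heptyl-6-methoxybenzoate
Conditions: H2 (1 atm), Pd/C (10 %), EtOAc, rt
Reagents that add atoms: none
Why: Hydrogenolysis of benzyl aryl ethers over palladium on carbon; the aryl ester, the tert-butyl ester, the methyl ether and the benzene rings are not reduced under these neutral conditions.

Step 8
Reactants: 14 tert-butyl 4-[(2,4-dihydroxy-6-pentylbenzoyl)oxy]-2-heptyl-6-methoxybenzoate
Product: 15 tert-butyl 2-heptyl-4-[(2-hydroxy-4-methoxy-6-pentylbenzoyl)oxy]-6-methoxybenzoate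
Conditions: MeI (1.1 equiv), K2CO3 (1.1 equiv), acetone, rt
Reagents that add atoms: iodomethane, CI
Why: Williamson methylation under a weak base; the C2 hydroxyl of ring A is hydrogen-bonded to the C7 carbonyl and is less acidic and less accessible, so the C4 phenoxide forms and is methylated first, as is usual for 2,4-dihydroxybenzoates, and without hydroxide or alkoxide the aryl ester is not attacked.

Step 9
Reactants: 15 tert-butyl 2-heptyl-4-[(2-hydroxy-4-methoxy-6-pentylbenzoyl)oxy]-6-methoxybenzoate
Product: 16 2-heptyl-4-[(2-hydroxy-4-methoxy-6-pentylbenzoyl)oxy]-6-methoxybenzoic acid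
Conditions: CF3CO2H–CH2Cl2 (1:4), 0 °C to rt
Reagents that add atoms: none
Why: Acidolysis of a tert-butyl ester by alkyl–oxygen cleavage (loss of the tert-butyl cation as isobutene); no nucleophile attacks an acyl carbon, so the aryl ester, the methyl ethers and the phenol are untouched.

## Compound list

1 | olivetol (5-pentylbenzene-1,3-diol) | CCCCCc1cc(O)cc(O)c1 | starting material
2 | benzyl bromide | BrCc1ccccc1 | starting material
3 | 1,3-bis(benzyloxy)-5-pentylbenzene | CCCCCc1cc(OCc2ccccc2)cc(OCc2ccccc2)c1 | intermediate
4 | 1,5-bis(benzyloxy)-2-iodo-3-pentylbenzene | CCCCCc1cc(OCc2ccccc2)cc(OCc2ccccc2)c1I | intermediate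
5 | 2-methoxy-6-methylbenzoic acid | Cc1cccc(OC)c1C(=O)O | starting material
6 | 1-iodohexane | CCCCCCI | starting material
7 | lithium 2-(lithiomethyl)-6-methoxybenzoate (dilithiated 2-methoxy-6-methylbenzoic acid; formed in the flask, not isolated) | [Li+].[Li+].[CH2-]c1cccc(OC)c1C(=O)[O-] | intermediate
8 | 2-heptyl-6-methoxybenzoic acid | CCCCCCCc1cccc(OC)c1C(=O)O | intermediate
9 | tert-butyl 2-heptyl-6-methoxybenzoate | CCCCCCCc1cccc(OC)c1C(=O)OC(C)(C)C | intermediate
10 | tert-butyl 2-heptyl-6-methoxy-4-(4,4,5,5-tetramethyl-1,3,2-dioxaborolan-2-yl)benzoate (formed in the flask, not isolated) | CCCCCCCc1cc(B2OC(C)(C)C(C)(C)O2)cc(OC)c1C(=O)OC(C)(C)C | intermediate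
11 | tert-butyl 2-heptyl-4-hydroxy-6-methoxybenzoate | CCCCCCCc1cc(O)cc(OC)c1C(=O)OC(C)(C)C | intermediate
12 | carbon monoxide | [C-]#[O+] | starting material
13 | tert-butyl 4-{[2,4-bis(benzyloxy)-6-pentylbenzoyl]oxy}-2-heptyl-6-methoxybenzoate | CCCCCCCc1cc(OC(=O)c2c(OCc3ccccc3)cc(OCc3ccccc3)cc2CCCCC)cc(OC)c1C(=O)OC(C)(C)C | intermediate
14 | tert-butyl 4-[(2,4-dihydroxy-6-pentylbenzoyl)oxy]-2-heptyl-6-methoxybenzoate | CCCCCCCc1cc(OC(=O)c2c(O)cc(O)cc2CCCCC)cc(OC)c1C(=O)OC(C)(C)C | intermediate
15 | tert-butyl 2-heptyl-4-[(2-hydroxy-4-methoxy-6-pentylbenzoyl)oxy]-6-methoxybenzoate | CCCCCCCc1cc(OC(=O)c2c(O)cc(OC)cc2CCCCC)cc(OC)c1C(=O)OC(C)(C)C | intermediate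
16 | 2-heptyl-4-[(2-hydroxy-4-methoxy-6-pentylbenzoyl)oxy]-6-methoxybenzoic acid | CCCCCCCc1cc(OC(=O)c2c(O)cc(OC)cc2CCCCC)cc(OC)c1C(=O)O | target

## Step count and risk

Total steps: 9. Longest linear sequence: 7 steps (steps 3, 4, 5, 6, 7, 8, 9, from 5 to 16). The ring A branch (steps 1 and 2) joins at step 6.

**Step 6 (key step).**
- Risk: capture of the crowded aroylpalladium by the phenoxide may be slow. Reduction of the C–I bond, or hydrolysis of the acylpalladium by traces of water, could then take over. Slow oxidative addition into the electron-rich, doubly flanked iodide could also let the catalyst aggregate before turnover.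
- Fallback: this sets out from 4 and gives up the carbonylative union. Iodine–lithium exchange with n-BuLi in THF at −78 °C and quenching with CO2 should give 2,4-bis(benzyloxy)-6-pentylbenzoic acid F1. Oxalyl chloride with catalytic DMF should convert it into 2,4-bis(benzyloxy)-6-pentylbenzoyl chloride F2. Acylation of phenol 11 with F2, Et3N and DMAP in CH2Cl2 returns to the route at 13.

**Step 5.**
- Risk: some borylation may occur at C5 next to the small methoxy group, or turnover on the electron-rich, crowded arene may be slow. Either would give isomeric or incompletely converted material after oxidation. Over-oxidation of the new phenol by the peroxysulfate is also possible.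
- Fallback: this abandons C–H functionalisation and carries the C4 oxygen from the start. It sets out from 1-iodohexane 6 and purchased methyl 2,4-dihydroxy-6-methylbenzoate F3, and is six operations long but regiochemically unambiguous.
  - Benzylation of the unchelated hydroxyl with 2 and K2CO3 in acetone gives methyl 4-(benzyloxy)-2-hydroxy-6-methylbenzoate F4.
  - Methylation of the chelated hydroxyl with MeI and K2CO3 in DMF gives methyl 4-(benzyloxy)-2-methoxy-6-methylbenzoate F5.
  - Lateral lithiation with LiN(iPr)2 at −78 °C and alkylation with 6 gives methyl 4-(benzyloxy)-2-heptyl-6-methoxybenzoate F6.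
  - Hydrolysis with KOH in aqueous DMSO at 100 °C gives 4-(benzyloxy)-2-heptyl-6-methoxybenzoic acid F7.
  - Esterification with tert-butyl 2,2,2-trichloroacetimidate gives tert-butyl 4-(benzyloxy)-2-heptyl-6-methoxybenzoate F8.
  - Hydrogenolysis over Pd/C returns to the route at 11.

**Step 8.**
- Risk: selectivity between the two phenols may be lost, giving double methylation. Under carbonate the ring A phenoxide may also expel the ring B phenoxide (a ketene-type fragmentation that the blocked acyl carbon favours), and the freed phenoxide would then be methylated irreversibly.
- Fallback: this sets out from 14 and replaces base-mediated alkylation by a Mitsunobu etherification (MeOH, PPh3, diisopropyl azodicarboxylate, THF, 0 °C to rt). It runs under neutral conditions, engages only the more acidic unchelated C4 hydroxyl, and returns at 15 without any new intermediate (F0).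

**Step 3.**
- Risk: the dilithio species 7 may form incompletely or aggregate. Proton exchange between 7 and the alkylated product could then give double alkylation at the benzylic carbon together with recovered 5.
- Fallback: this sets out from 5 and reverses the order. Esterification with tert-butyl 2,2,2-trichloroacetimidate gives tert-butyl 2-methoxy-6-methylbenzoate F9. Its benzylic monoanion (LiN(iPr)2, THF, −78 °C) is alkylated with 6, returning to the route at 9 and bypassing 8.

## Further compounds

F1 | step 6 | 2,4-bis(benzyloxy)-6-pentylbenzoic acid | CCCCCc1cc(OCc2ccccc2)cc(OCc2ccccc2)c1C(=O)O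
F2 | step 6 | 2,4-bis(benzyloxy)-6-pentylbenzoyl chloride | CCCCCc1cc(OCc2ccccc2)cc(OCc2ccccc2)c1C(=O)Cl
F3 | step 5 | methyl 2,4-dihydroxy-6-methylbenzoate | COC(=O)c1c(C)cc(O)cc1O
F4 | step 5 | methyl 4-(benzyloxy)-2-hydroxy-6-methylbenzoate | COC(=O)c1c(C)cc(OCc2ccccc2)cc1O
F5 | step 5 | methyl 4-(benzyloxy)-2-methoxy-6-methylbenzoate | COC(=O)c1c(C)cc(OCc2ccccc2)cc1OC
F6 | step 5 | methyl 4-(benzyloxy)-2-heptyl-6-methoxybenzoate | CCCCCCCc1cc(OCc2ccccc2)cc(OC)c1C(=O)OC
F7 | step 5 | 4-(benzyloxy)-2-heptyl-6-methoxybenzoic acid | CCCCCCCc1cc(OCc2ccccc2)cc(OC)c1C(=O)O
F8 | step 5 | tert-butyl 4-(benzyloxy)-2-heptyl-6-methoxybenzoate | CCCCCCCc1cc(OCc2ccccc2)cc(OC)c1C(=O)OC(C)(C)C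
F0 | step 8 | none | none
F9 | step 3 | tert-butyl 2-methoxy-6-methylbenzoate | Cc1cccc(OC)c1C(=O)OC(C)(C)C
A1 | alternative 1 | tert-butyl 2-heptyl-6-methoxy-4-[(3,5,7-trioxododecanoyl)oxy]benzoate | CCCCCCCc1cc(OC(=O)CC(=O)CC(=O)CC(=O)CCCCC)cc(OC)c1C(=O)OC(C)(C)C
A2 | alternative 1 | tert-butyl 4-[(2,4-dihydroxy-6-pentylbenzoyl)oxy]-2-heptyl-6-methoxybenzoate | CCCCCCCc1cc(OC(=O)c2c(O)cc(O)cc2CCCCC)cc(OC)c1C(=O)OC(C)(C)C
A3 | alternative 2 | 4-[(benzyloxy)carbonyl]-3-heptyl-5-methoxyphenyl 4-(benzyloxy)-2-oxo-6-pentyl-2H-pyran-5-carboxylate | CCCCCCCc1cc(OC(=O)c2c(OCc3ccccc3)cc(=O)oc2CCCCC)cc(OC)c1C(=O)OCc1ccccc1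
A4 | alternative 2 | 1,1-dimethoxyethene | C=C(OC)OC
A5 | alternative 2 | benzyl 4-{[2-(benzyloxy)-4-methoxy-6-pentylbenzoyl]oxy}-2-heptyl-6-methoxybenzoate | CCCCCCCc1cc(OC(=O)c2c(OCc3ccccc3)cc(OC)cc2CCCCC)cc(OC)c1C(=O)OCc1ccccc1
A6 | alternative 3 | tert-butyl 2-heptyl-6-methoxy-4-(oct-2-ynoyloxy)benzoate | CCCCCCCc1cc(OC(=O)C#CCCCCC)cc(OC)c1C(=O)OC(C)(C)C
A7 | alternative 3 | 1,3-dimethoxy-1-(trimethylsilyloxy)buta-1,3-diene | C=C(OC)C=C(OC)O[Si](C)(C)C
A8 | alternative 3 | tert-butyl 2-heptyl-4-[(2-hydroxy-4-methoxy-6-pentylbenzoyl)oxy]-6-methoxybenzoate | CCCCCCCc1cc(OC(=O)c2c(O)cc(OC)cc2CCCCC)cc(OC)c1C(=O)OC(C)(C)C
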